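The α-methylene-γ-lactone is cut across O–C6 and C11–C7, and the three-atom unit O–C12–C11 is delivered from the C8 oxygen. The structure allows this because O8 and the methylene carbon C13 are 1,5-related through C8, C7 and C11, so an ether O8–C13 makes a temporary tetrahydrofuran. The precursor is a (Z)-C6=C7 allylic ether whose O8–C13H2 arm ends in a 2-iodomalonate carbon (C11). Iodine-atom-transfer 5-exo cyclisation forms C11–C7, and the C6 iodide is then displaced by an ester oxygen, closing the lactone in the same operation. The tetrahydrofuran masks the methylene during ten-membered ring closure; its opening, Mitsunobu inversion at C8 and HBr loss finish the route.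

Key step: step 9

Remark on numbering: germacranolide numbering is used throughout. C1–C10 are the ring carbons (C1=C10 enoate, C4 bearing C15H2OH, C6 bearing the lactone oxygen, C8 bearing O8). C11–C13 are the acrylate unit (C12 carbonyl, C13 methylene), and C14 is the methyl ester carbon.

Remark on C8: the radical ring closure is expected to set C7 trans to C8. C8 is therefore carried in the epimeric configuration from step 6 and inverted when the acyl group is installed in step 16.

Remark on materials: 10 and 14 are taken to be catalogue compounds; 14 is distilled before use.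

**Step 1**
Reactants: 1 hex-5-enoic acid; 2 (R)-4-benzyloxazolidin-2-one
Product: 4 (R)-4-benzyl-3-(hex-5-enoyl)oxazolidin-2-one, via mixed pivalic anhydride 3 (not isolated)
Conditions: PivCl, Et3N, THF, −20 °C; then 2, LiCl, −20 °C → rt
Reagents that add atoms: none
Why: Mixed-anhydride N-acylation of the Evans auxiliary is a standard imide formation and creates no stereocentre.

**Step 2**
Reactants: 4 (R)-4-benzyl-3-(hex-5-enoyl)oxazolidin-2-one; 5 3-bromoprop-1-yne
Product: 6 (R)-4-benzyl-3-[(2S)-2-(prop-2-yn-1-yl)hex-5-enoyl]oxazolidin-2-one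
Conditions: NaHMDS, THF, −78 °C; then 5, −78 → −45 °C
Reagents that add atoms: none
Why: Evans asymmetric alkylation, in which the chelated (Z)-sodium enolate is attacked by the propargylic bromide on the face opposite the benzyl group of the (R)-auxiliary, should set C4 as (S).

**Step 3**
Reactants: 6 alkylated imide
Product: 7 (2S)-2-(prop-2-yn-1-yl)hex-5-en-1-ol
Conditions: LiBH4, MeOH (1 equiv), Et2O, 0 °C
Reagents that add atoms: none
Why: Reductive cleavage of the N-acyl oxazolidinone gives the C15 alcohol without touching the alkyne or alkene and without epimerising C4.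

**Step 4**
Reactants: 7 (2S)-2-(prop-2-yn-1-yl)hex-5-en-1-ol; 8 tert-butyl(chloro)diphenylsilane
Product: 9 tert-butyl(diphenyl){[(2S)-2-(prop-2-yn-1-yl)hex-5-en-1-yl]oxy}silane
Conditions: imidazole, CH2Cl2, rt
Reagents that add atoms: 8 tert-butyl(chloro)diphenylsilane, CC(C)(C)[Si](Cl)(c1ccccc1)c1ccccc1
Why: Standard silylation installs a TBDPS ether that should outlast the later base, radical, acid and Lewis-acid steps.

**Step 5**
Reactants: 9 silyl ether alkyne; 10 2-(tert-butyldimethylsilyloxy)-N-methoxy-N-methylacetamide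
Product: 11 (6S)-1-(tert-butyldimethylsilyloxy)-6-[(tert-butyldiphenylsilyloxy)methyl]dec-9-en-3-yn-2-one
Conditions: n-BuLi, THF, −78 °C; then 10, −78 → 0 °C; aq. NH4Cl
Reagents that add atoms: none
Why: Weinreb ketone synthesis, in which the lithium acetylide adds once to the amide and the chelated tetrahedral intermediate collapses to the ynone only on work-up.

**Step 6**
Reactants: 11 ynone
Product: 12 (2R,6S)-1-(tert-butyldimethylsilyloxy)-6-[(tert-butyldiphenylsilyloxy)methyl]dec-9-en-3-yn-2-ol
Conditions: Ru[(S,S)-TsNCH(Ph)CH(Ph)NH](p-cymene) (1 mol%), i-PrOH, rt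
Reagents that add atoms: none
Why: Noyori asymmetric transfer hydrogenation of an alkynyl ketone, in which the (S,S)-catalyst treats the alkynyl group as the π-substituent and is expected, by analogy with alkynyl methyl ketones, to give the (R)-carbinol at C8.

**Step 7**
Reactants: 12 propargylic alcohol
Product: 13 (2R,3Z,6S)-1-(tert-butyldimethylsilyloxy)-6-[(tert-butyldiphenylsilyloxy)methyl]deca-3,9-dien-2-ol
Conditions: H2 (1 atm), Lindlar catalyst, quinoline, EtOAc, rt, stopped after 1 equiv H2
Reagents that add atoms: none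
Why: Lindlar semihydrogenation adds H2 syn to the alkyne and should give the (Z)-C6=C7 alkene while the terminal alkene is kept by limiting the hydrogen uptake.

**Step 8**
Reactants: 13 (Z)-allylic alcohol; 14 diethyl 2-methylidenepropanedioate; 15 N-iodosuccinimide
Product: 17 diethyl 2-iodo-2-(alkoxymethyl)propanedioate in which the alkoxy group is the C8 oxygen of 13, via potassium malonate enolate 16 (not isolated)
Conditions: KHMDS (1.0 equiv), THF, −78 °C, 5 min; 14, −78 °C; then 15, −78 → −40 °C, dark
Reagents that add atoms: 15 N-iodosuccinimide, O=C1CCC(=O)N1I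
Why: Oxa-Michael addition of the potassium alkoxide to the doubly activated alkene gives a malonate enolate that is iodinated in the same flask, and working at −78 °C within minutes should forestall 1,2-silyl migration from O9; no stereocentre is formed.

**Step 9**
Reactants: 17 iodomalonate
Product: 19 tetrahydrofuran-fused lactone ethyl ester (lactone ring O–C6–C7–C11–C12, tetrahydrofuran ring C7–C8–O8–C13–C11, CO2Et on C11), via C6 iodide diester 18 (not isolated)
Conditions: (Bu3Sn)2 (10 mol%), hν (sunlamp), PhH (0.02 M), 80 °C; then n-Bu4NI (0.3 equiv), DMF, 90 °C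
Reagents that add atoms: none
Why: Tin-radical/light initiation abstracts iodine from 17, the malonyl radical C11 adds to C7 of the (Z)-alkene, the C6 radical takes iodine from a second molecule of 17 (chain transfer) to give 18, and on heating the ester carbonyl cis to C6 displaces iodide and loses iodoethane. The closest known reaction type is the iodomalonate atom-transfer radical cyclisation followed by thermal lactonisation of the γ-iodo malonate (atom-transfer radical annulation). The tetrahydrofuran ring closes by 5-exo-trig radical addition and the lactone ring by 5-exo-tet O-alkylation, which can only give the cis-fused bicycle and so fixes C11. C7 is set by C8: allylic 1,3-strain in the (Z)-allylic ether holds H8 in the alkene plane, the tethered radical attacks the face that carries O8, and C9 should end trans to C6 on the new ring. C6 is set in the lactonisation, where iodide exchange (Bu4NI) interconverts the two C6 iodides and closure through the less hindered arrangement should place C5 on the convex face, trans to C8. The step needs 5-exo closure to beat 6-endo closure and intermolecular addition to the terminal alkene, which the three-atom tether and high dilution secure, and iodine transfer from the iodomalonate is far faster than 6-exo cyclisation of the C6 radical onto C1.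

**Step 10**
Reactants: 19 lactone ethyl ester
Product: 22 tetrahydrofuran-fused lactone with H on C11 (C9 still as TBS ether), via hydroxy diacid 20 (not isolated), via carboxy lactone 21 (not isolated)
Conditions: LiOH, THF/MeOH/H2O, 50 °C; 1 M HCl to pH 3, 0 °C → rt; then PhMe, 110 °C
Reagents that add atoms: none
Why: Saponification opens the lactone and hydrolyses the remaining ester, acidification relactonises through the carboxyl cis to C6 (the C6–O bond is never broken), and the α-carboxy lactone undergoes malonic-type thermal decarboxylation to the only possible cis-fused lactone.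

**Step 11**
Reactants: 22 lactone TBS ether
Product: 23 tetrahydrofuran-fused lactone with free C9 hydroxyl
Conditions: CSA (10 mol%), MeOH/CH2Cl2, 0 °C
Reagents that add atoms: none
Why: Acid-catalysed methanolysis removes a primary TBS ether selectively in the presence of the much more acid-stable TBDPS ether.

**Step 12**
Reactants: 23 primary alcohol; 24 trimethyl phosphonoacetate
Product: 26 methyl 2-(dimethoxyphosphoryl)propanoate carrying the tetrahydrofuran-fused lactone at C3 (new C9–C10 bond; C10 epimers), via primary triflate 25 (not isolated)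
Conditions: Tf2O, 2,6-lutidine, CH2Cl2, −78 °C; then NaCH(CO2Me)P(O)(OMe)2 (from 24 and NaH), THF/DMF, −78 → 0 °C
Reagents that add atoms: none
Why: The primary triflate C-alkylates the soft sodium phosphonoacetate (malonate-type SN2 alkylation) at low temperature, where the lactone α-proton is not removed, and the C10 centre formed as a mixture is destroyed in step 14.

**Step 13**
Reactants: 26 phosphonoacetate; 27 ozone
Product: 29 C1 aldehyde, via ozonide 28 (not isolated)
Conditions: O3, CH2Cl2, −78 °C; then PPh3, −78 °C → rt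
Reagents that add atoms: 27 ozone, [O-][O+]=O
Why: Ozonolysis with reductive work-up cleaves the only remaining C=C bond to the C1 aldehyde.

**Step 14**
Reactants: 29 aldehyde phosphonoacetate
Product: 30 ten-membered (E)-enoate macrocycle with the tetrahydrofuran-fused lactone intact
Conditions: LiCl, DBU, MeCN (1 mM, syringe-pump addition), rt
Reagents that add atoms: none
Why: Intramolecular Horner–Wadsworth–Emmons olefination under Masamune–Roush conditions at high dilution should close the ten-membered ring, and the α-substituted phosphonoacetate gives the (E)-enoate (C2 trans to CO2Me), which is also the ring-cis alkene that a ten-membered ring prefers.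

**Step 15**
Reactants: 30 macrocycle; 31 bromodimethylborane
Product: 32 C13 bromide with free C8 hydroxyl (8-epi alcohol)
Conditions: Me2BBr, Et3N (cat.), CH2Cl2, −78 → 0 °C; aq. NaHCO3; used at once
Reagents that add atoms: 31 bromodimethylborane, CB(C)Br
Why: Guindon cleavage of a cyclic ether, in which bromide opens the boron-activated oxonium at the less hindered primary carbon C13 (SN2), should free O8–H and leave the methylene masked as a β-bromo lactone while esters, lactone and TBDPS ether survive.

**Step 16**
Reactants: 32 bromo alcohol; 33 (S)-2-methylbutanoic acid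
Product: 35 15-O-TBDPS ether of the target, via bromo ester 34 (not isolated)
Conditions: PPh3, DIAD, PhMe, 0 °C → rt; then DBU, rt
Reagents that add atoms: none
Why: Mitsunobu esterification inverts C8 to the (R) configuration of the target (SN2 on the alkoxyphosphonium) while installing the (S)-2-methylbutanoate, and DBU then removes HBr across C11–C13 (elimination of a β-bromo lactone) to release the α-methylene lactone.

**Step 17**
Reactants: 35 silyl ether
Product: 36 target CNP0141952.2
Conditions: HF·pyridine, pyridine, THF, 0 °C → rt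
Reagents that add atoms: none
Why: Buffered fluoride desilylation frees the C15 alcohol under conditions that should neither add to the α-methylene lactone nor move the esters.

**Compound list**

1 | hex-5-enoic acid | C=CCCCC(=O)O | starting material
2 | (R)-4-benzyloxazolidin-2-one | O=C1N[C@H](Cc2ccccc2)CO1 | starting material
3 | hex-5-enoic pivalic anhydride | C=CCCCC(=O)OC(=O)C(C)(C)C | intermediate
4 | (R)-4-benzyl-3-(hex-5-enoyl)oxazolidin-2-one | C=CCCCC(=O)N1[C@H](Cc2ccccc2)COC1=O | intermediate
5 | 3-bromoprop-1-yne | C#CCBr | starting material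
6 | (R)-4-benzyl-3-[(2S)-2-(prop-2-yn-1-yl)hex-5-enoyl]oxazolidin-2-one | C#CC[C@@H](C(=O)N1[C@H](Cc2ccccc2)COC1=O)CCC=C | intermediate
7 | (2S)-2-(prop-2-yn-1-yl)hex-5-en-1-ol | C#CC[C@@H](CO)CCC=C | intermediate
8 | tert-butyl(chloro)diphenylsilane | CC(C)(C)[Si](Cl)(c1ccccc1)c1ccccc1 | starting material
9 | tert-butyl(diphenyl){[(2S)-2-(prop-2-yn-1-yl)hex-5-en-1-yl]oxy}silane | C#CC[C@@H](CO[Si](c1ccccc1)(c1ccccc1)C(C)(C)C)CCC=C | intermediate
10 | 2-(tert-butyldimethylsilyloxy)-N-methoxy-N-methylacetamide | CON(C)C(=O)CO[Si](C)(C)C(C)(C)C | starting material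
11 | (6S)-1-(tert-butyldimethylsilyloxy)-6-[(tert-butyldiphenylsilyloxy)methyl]dec-9-en-3-yn-2-one | CC(C)(C)[Si](C)(C)OCC(=O)C#CC[C@@H](CO[Si](c1ccccc1)(c1ccccc1)C(C)(C)C)CCC=C | intermediate
12 | (2R,6S)-1-(tert-butyldimethylsilyloxy)-6-[(tert-butyldiphenylsilyloxy)methyl]dec-9-en-3-yn-2-ol | CC(C)(C)[Si](C)(C)OC[C@H](O)C#CC[C@@H](CO[Si](c1ccccc1)(c1ccccc1)C(C)(C)C)CCC=C | intermediate
13 | (2R,3Z,6S)-1-(tert-butyldimethylsilyloxy)-6-[(tert-butyldiphenylsilyloxy)methyl]deca-3,9-dien-2-ol | CC(C)(C)[Si](C)(C)OC[C@H](O)/C=C\C[C@@H](CO[Si](c1ccccc1)(c1ccccc1)C(C)(C)C)CCC=C | intermediate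
14 | diethyl 2-methylidenepropanedioate (diethyl methylenemalonate) | C=C(C(=O)OCC)C(=O)OCC | starting material
15 | N-iodosuccinimide | O=C1CCC(=O)N1I | starting material
16 | potassium enolate of the diethyl (alkoxymethyl)malonate formed from 13 and 14 (O8–C13 ether, enolate carbon C11) | CC(C)(C)[Si](C)(C)OC[C@H](OCC(C(=O)OCC)=C([O-])OCC)/C=C\C[C@@H](CO[Si](c1ccccc1)(c1ccccc1)C(C)(C)C)CCC=C.[K+] | intermediate
17 | diethyl 2-iodo-2-({[(2R,3Z,6S)-1-(tert-butyldimethylsilyloxy)-6-[(tert-butyldiphenylsilyloxy)methyl]deca-3,9-dien-2-yl]oxy}methyl)propanedioate | CC(C)(C)[Si](C)(C)OC[C@H](OCC(I)(C(=O)OCC)C(=O)OCC)/C=C\C[C@@H](CO[Si](c1ccccc1)(c1ccccc1)C(C)(C)C)CCC=C | intermediate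
18 | diethyl tetrahydrofuran-3,3-dicarboxylate with CH2OTBS on C8 and the 1-iodoalkyl chain (C6 iodide, both epimers) on C7, C7/C8 trans | CCOC(=O)C1(C(=O)OCC)CO[C@@H](CO[Si](C)(C)C(C)(C)C)[C@@H]1C(I)C[C@@H](CO[Si](c2ccccc2)(c2ccccc2)C(C)(C)C)CCC=C | intermediate
19 | ethyl 2-oxo-3,7-dioxabicyclo[3.3.0]octane-1-carboxylate, cis-fused, with the (2S)-2-[(tert-butyldiphenylsilyloxy)methyl]hex-5-enyl chain on C6 (trans to C8) and CH2OTBS on C8 (trans to C6); C6 and C7 as in the target, C8 epimeric | O=C1O[C@H](C[C@@H](CO[Si](c3ccccc3)(c3ccccc3)C(C)(C)C)CCC=C)[C@@H]2[C@@]1(C(=O)OCC)CO[C@H]2CO[Si](C)(C)C(C)(C)C | intermediate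
20 | tetrahydrofuran-3,3-dicarboxylic acid with CH2OTBS on C8 and the 1-hydroxyalkyl chain (free C6 hydroxyl) on C7 | OC(=O)C1(C(=O)O)CO[C@@H](CO[Si](C)(C)C(C)(C)C)[C@@H]1[C@H](O)C[C@@H](CO[Si](c2ccccc2)(c2ccccc2)C(C)(C)C)CCC=C | intermediate
21 | carboxylic acid corresponding to 19 (CO2H on C11) | O=C1O[C@H](C[C@@H](CO[Si](c3ccccc3)(c3ccccc3)C(C)(C)C)CCC=C)[C@@H]2[C@@]1(C(=O)O)CO[C@H]2CO[Si](C)(C)C(C)(C)C | intermediate
22 | cis-fused 3,7-dioxabicyclo[3.3.0]octan-2-one with H on C11, chain on C6 and CH2OTBS on C8 as in 19 | O=C1O[C@H](C[C@@H](CO[Si](c3ccccc3)(c3ccccc3)C(C)(C)C)CCC=C)[C@@H]2[C@H]1CO[C@H]2CO[Si](C)(C)C(C)(C)C | intermediate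
23 | alcohol from 22 (CH2OH on C8) | O=C1O[C@H](C[C@@H](CO[Si](c3ccccc3)(c3ccccc3)C(C)(C)C)CCC=C)[C@@H]2[C@H]1CO[C@H]2CO | intermediate
24 | trimethyl phosphonoacetate | COC(=O)CP(=O)(OC)OC | starting material
25 | primary triflate of 23 | O=C1O[C@H](C[C@@H](CO[Si](c3ccccc3)(c3ccccc3)C(C)(C)C)CCC=C)[C@@H]2[C@H]1CO[C@H]2COS(=O)(=O)C(F)(F)F | intermediate
26 | methyl 2-(dimethoxyphosphoryl)-3-(bicyclic lactone C8-yl)propanoate, C10 epimers, terminal alkene retained | O=C1O[C@H](C[C@@H](CO[Si](c3ccccc3)(c3ccccc3)C(C)(C)C)CCC=C)[C@@H]2[C@H]1CO[C@H]2CC(C(=O)OC)P(=O)(OC)OC | intermediate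
27 | ozone | [O-][O+]=O | starting material
28 | 1,2,4-trioxolane (ozonide) of 26 | O=C1O[C@H](C[C@@H](CO[Si](c3ccccc3)(c3ccccc3)C(C)(C)C)CCC4OCOO4)[C@@H]2[C@H]1CO[C@H]2CC(C(=O)OC)P(=O)(OC)OC | intermediate
29 | C1 aldehyde of the phosphonoacetate | O=C1O[C@H](C[C@@H](CO[Si](c3ccccc3)(c3ccccc3)C(C)(C)C)CCC=O)[C@@H]2[C@H]1CO[C@H]2CC(C(=O)OC)P(=O)(OC)OC | intermediate
30 | tricyclic macrocycle: ten-membered ring with (E)-C1=C10 methyl enoate, 6,12-lactone and O8–C13 tetrahydrofuran, 15-O-TBDPS; C4, C6, C7 as in the target, C8 epimeric, H7/H11 cis | C3[C@H]1C(=O)O[C@@H]2C[C@@H](CO[Si](c4ccccc4)(c4ccccc4)C(C)(C)C)CC/C=C(/C(=O)OC)C[C@H](O3)[C@@H]12 | intermediate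
31 | bromodimethylborane | CB(C)Br | starting material
32 | 13-bromo-11,13-dihydro-8-epi alcohol: 6,12-lactone with CH2Br on C11, free 8-OH, 15-O-TBDPS | BrC[C@H]1C(=O)O[C@@H]2C[C@@H](CO[Si](c3ccccc3)(c3ccccc3)C(C)(C)C)CC/C=C(/C(=O)OC)C[C@H](O)[C@@H]12 | intermediate
33 | (S)-2-methylbutanoic acid | CC[C@H](C)C(=O)O | starting material
34 | 13-bromo-11,13-dihydro 8-O-[(S)-2-methylbutanoyl] ester (C8 as in the target), 15-O-TBDPS | BrC[C@H]1C(=O)O[C@@H]2C[C@@H](CO[Si](c3ccccc3)(c3ccccc3)C(C)(C)C)CC/C=C(/C(=O)OC)C[C@@H](OC(=O)[C@@H](C)CC)[C@@H]12 | intermediate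
35 | 15-O-tert-butyldiphenylsilyl ether of the target | C=C1C(=O)O[C@@H]2C[C@@H](CO[Si](c3ccccc3)(c3ccccc3)C(C)(C)C)CC/C=C(/C(=O)OC)C[C@@H](OC(=O)[C@@H](C)CC)[C@@H]12 | intermediate
36 | CNP0141952.2 | C=C1C(=O)O[C@@H]2C[C@@H](CO)CC/C=C(/C(=O)OC)C[C@@H](OC(=O)[C@@H](C)CC)[C@@H]12 | target

Total step count: 17
Longest linear sequence: 17 steps (1 → 36; every other input is a purchased compound)

**Steps most likely to fail**

1. Step 9 (key step). Iodine atoms may isomerise the (Z)-alkene before ring closure, which would weaken the facial control at C7. Non-selective iodine transfer followed by stereospecific closure may also give both C6 epimers, and the malonyl radical may add to the terminal alkene of a second molecule. The fallback makes the two bonds in separate oxidative and ionic events; it sets out from 13 and returns at 19. Conjugate addition of the alkoxide of 13 to 14 with a protic quench gives the diethyl (alkoxymethyl)malonate F1. Mn(OAc)3/Cu(OAc)2 oxidative radical cyclisation in EtOH (5-exo, C11–C7) with copper-mediated loss of a C5 hydrogen gives the (E)-C5=C6 alkenyl tetrahydrofuran diester F2. Iodolactonisation of one ester onto C6 (I2, MeCN, equilibrating conditions) gives the C5 iodo lactone ester F3. Bu3SnH at high concentration with AIBN then removes the iodide and gives 19.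

2. Step 14. Intermolecular olefination (cyclodimerisation) may compete with closure of the strained ten-membered ring, and the aldehyde may enolise or condense under the basic conditions. The fallback closes the ring by metathesis; it sets out from 26 and returns at 30, replacing steps 13 and 14. HWE olefination of 26 with formaldehyde (aq. CH2O, K2CO3) gives the 2-substituted acrylate F4. Ring-closing metathesis of F4 with the terminal alkene (Hoveyda–Grubbs II, PhMe, 80 °C, high dilution) forms the C1=C10 enoate and gives 30.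

3. Step 16. SN2 displacement at the hindered ring carbinol C8 may be slow, so that elimination, acyl transfer with retention, or translactonisation of the free hydroxyl onto C12 or C14 takes over. The fallback inverts C8 by oxidation and reduction; it sets out from 32 and returns at 34. Dess–Martin oxidation of 32 gives the C8 ketone F5. Luche reduction (NaBH4, CeCl3, MeOH, −78 °C), with hydride expected to approach anti to the C7–C11 bond, gives the target-configured C8 alcohol F6. Esterification of F6 with 33 (DCC, cat. DMAP) gives 34, which is treated with DBU as in step 16.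

**Further compounds**

F1 | step 9 | diethyl 2-({[(2R,3Z,6S)-1-(tert-butyldimethylsilyloxy)-6-[(tert-butyldiphenylsilyloxy)methyl]deca-3,9-dien-2-yl]oxy}methyl)propanedioate | CC(C)(C)[Si](C)(C)OC[C@H](OCC(C(=O)OCC)C(=O)OCC)/C=C\C[C@@H](CO[Si](c1ccccc1)(c1ccccc1)C(C)(C)C)CCC=C
F2 | step 9 | diethyl tetrahydrofuran-3,3-dicarboxylate with CH2OTBS on C8 and an (E)-C5=C6 alkenyl chain on C7, C7/C8 trans | CCOC(=O)C1(C(=O)OCC)CO[C@@H](CO[Si](C)(C)C(C)(C)C)[C@@H]1/C=C/[C@@H](CO[Si](c2ccccc2)(c2ccccc2)C(C)(C)C)CCC=C
F3 | step 9 | C5 iodide of lactone ester 19 (iodine on the chain carbon next to C6, both epimers) | O=C1O[C@H](C(I)[C@@H](CO[Si](c3ccccc3)(c3ccccc3)C(C)(C)C)CCC=C)[C@@H]2[C@@]1(C(=O)OCC)CO[C@H]2CO[Si](C)(C)C(C)(C)C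
F4 | step 14 | methyl 2-methylidene-3-(bicyclic lactone C8-yl)propanoate (2-substituted acrylate, terminal alkene retained) | O=C1O[C@H](C[C@@H](CO[Si](c3ccccc3)(c3ccccc3)C(C)(C)C)CCC=C)[C@@H]2[C@H]1CO[C@H]2CC(=C)C(=O)OC
F5 | step 16 | C8 ketone of 32 | BrC[C@H]1C(=O)O[C@@H]2C[C@@H](CO[Si](c3ccccc3)(c3ccccc3)C(C)(C)C)CC/C=C(/C(=O)OC)CC(=O)[C@@H]12
F6 | step 16 | C8 epimer of 32 (8-hydroxyl configured as in the target) | BrC[C@H]1C(=O)O[C@@H]2C[C@@H](CO[Si](c3ccccc3)(c3ccccc3)C(C)(C)C)CC/C=C(/C(=O)OC)C[C@@H](O)[C@@H]12
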